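In eudesmane numbering, ring A (C1–C5, C10) carries its two hydroxyls on adjacent C3/C4, a masked C3=C4 alkene next to quaternary C10, so the decalin is the adduct of a type 1 intramolecular Diels–Alder reaction. Heating an acyclic 1,7,9-decatriene (diene C2=C3–C4(Me)=C5, dienophile C1=C10(Me), tether C6–C9) forms C1–C2 and C5–C10, both rings and the C5/C10 stereocentres at once. The C4 methyl acts as a steric directing group, so C6 is carried as the equatorial (6α) carbinol, set together with C7 in one allylboration, then inverted by oxidation and reduction; C3/C4 follow by α-epoxidation and trans-diaxial hydrolysis.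

Key step: step 5

Remark: locants follow eudesmane numbering (decalin C1–C10; methyl on C4 and C10, isopropyl on C7, benzoate on C6; β is the face of the C10 methyl). Compound 1 is taken as the purchased (E) isomer and 4 as the purchased (Z) isomer. (−)-Ipc2BOMe is (−)-B-methoxydiisopinocampheylborane from (+)-α-pinene, COB([C@@H]1C[C@@H]2C[C@H]([C@H]1C)C2(C)C)[C@@H]1C[C@@H]2C[C@H]([C@H]1C)C2(C)C, assumed to deliver the allyl unit to the Si face of an aldehyde as its parent allyl and crotyl reagents do.

Step 1
Reactants: 1 (2E)-3-methylpent-2-en-4-yn-1-ol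
Product: 2 (2E)-3-methylpenta-2,4-dien-1-ol
Conditions: H2 (1 atm), Pd/CaCO3 poisoned with Pb(OAc)2, quinoline, EtOAc, 0 °C, stopped after 1 equiv H2
Reagents that add atoms: none
Why: Lindlar semi-hydrogenation should reduce only the terminal alkyne to the vinyl group and leave the (E)-trisubstituted alkene untouched, giving the C2=C3–C4(Me)=C5 diene with the geometry of the starting material.

Step 2
Reactants: 2 (2E)-3-methylpenta-2,4-dien-1-ol
Product: 3 (2E)-3-methylpenta-2,4-dienal
Conditions: MnO2 (activated, excess), CH2Cl2, rt; used at once as a cold solution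
Reagents that add atoms: none
Why: MnO2 should oxidise the allylic alcohol chemoselectively to the enal under neutral conditions without E/Z isomerisation (allylic oxidation).

Step 3
Reactants: 3 (2E)-3-methylpenta-2,4-dienal; 4 (Z)-4-methylpent-2-ene
Product: 8 (3R,4S,5E)-6-methyl-3-(propan-2-yl)octa-1,5,7-trien-4-ol, via allylpotassium 5 (not isolated), via allylborane 6 (not isolated), via borinate 7 (not isolated)
Conditions: 4, n-BuLi, KOt-Bu, THF, −78 to −45 °C; (−)-Ipc2BOMe, −78 °C; BF3·OEt2; 3, −78 °C; then NaOH, H2O2, 0 °C to rt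
Reagents that add atoms: (Z)-4-methylpent-2-ene 4, C/C=C\C(C)C
Why: Brown-type asymmetric allylboration after Schlosser metalation: the (Z)-allylborane reacts through a closed chair transition state, so Z geometry should give the syn C6/C7 pair and the isopinocampheyl groups should direct C–C bond formation to the Si face of the aldehyde, setting both stereocentres by reagent control.

Step 4
Reactants: 8 (3R,4S,5E)-6-methyl-3-(propan-2-yl)octa-1,5,7-trien-4-ol; 9 2-bromopropene
Product: 11 (3E,5S,6S)-3,9-dimethyl-6-(propan-2-yl)deca-1,3,9-trien-5-ol, via alkylborane 10 (not isolated)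
Conditions: 9-BBN (1.1 equiv), THF, 0 °C to rt; then 9, Pd(dppf)Cl2 (cat.), NaOH (aq.), THF, 50 °C
Reagents that add atoms: 2-bromopropene 9, CC(Br)=C
Why: 9-BBN should hydroborate the isolated monosubstituted vinyl group anti-Markovnikov faster than it attacks the conjugated diene or the hindered secondary hydroxyl, and the B-alkyl Suzuki–Miyaura coupling with the vinyl bromide then forms C9–C10 without touching the stereocentres.

Step 5
Reactants: 11 (3E,5S,6S)-3,9-dimethyl-6-(propan-2-yl)deca-1,3,9-trien-5-ol
Product: 12 (1S,2S,4aR,8aR)-4a,8-dimethyl-2-(propan-2-yl)-1,2,3,4,4a,5,6,8a-octahydronaphthalen-1-ol (trans-fused; 6α-OH equatorial; 7β-isopropyl equatorial; 10β-methyl; 5α-H)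
Conditions: toluene (0.01 M, degassed), BHT, 200–220 °C, sealed silanised tube
Reagents that add atoms: none
Why: Concerted, suprafacial thermal [4+2] cycloaddition of the (E)-diene C2=C3–C4(Me)=C5 with the unactivated 1,1-disubstituted alkene C1=C10, the closest known reaction type being the type 1 intramolecular Diels–Alder reaction of 1,7,9-decatrienes. Ring A closes as the new cyclohexene (bonds C1–C2 and C5–C10, alkene left at C3=C4) and ring B closes in the same event as a six-membered carbocycle through the chair-like C6–C9 tether. C5 is controlled by C6 and C7: the C4 methyl is cis to C6 on the diene, so allylic 1,3-strain keeps H6 in the diene plane next to it and the hydroxyl outside (future equatorial), and the same chair carries the isopropyl group equatorial, which fixes the diene face. C10 is controlled by the anti (exo) arrangement of the tether, which leaves the dienophile methyl axial and gives the trans fusion with the methyl anti to H5. The selectivity needed is trans over cis fusion and one diene face; the cis-fused arrangements would push the C6 oxygen or the C6–C7 bond against the C4 methyl and the other face would need both the C6 and C7 substituents axial, so the C4 methyl acts as a built-in steric directing group, although the trans preference is expected and not assured. The price is that the hydroxyl emerges equatorial (6α), which steps 6 and 7 correct.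

Step 6
Reactants: 12 (1S,2S,4aR,8aR)-4a,8-dimethyl-2-(propan-2-yl)-1,2,3,4,4a,5,6,8a-octahydronaphthalen-1-ol
Product: 13 (2S,4aR,8aR)-4a,8-dimethyl-2-(propan-2-yl)-3,4,4a,5,6,8a-hexahydronaphthalen-1(2H)-one
Conditions: Pr4N[RuO4] (cat.), NMO, 4 Å MS, CH2Cl2, rt
Reagents that add atoms: none
Why: Ley–Griffith oxidation should convert the equatorial carbinol to the C6 ketone under neutral conditions, erasing the relay stereocentre without epimerising C5 or C7 or moving the C3=C4 alkene into conjugation.

Step 7
Reactants: 13 (2S,4aR,8aR)-4a,8-dimethyl-2-(propan-2-yl)-3,4,4a,5,6,8a-hexahydronaphthalen-1(2H)-one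
Product: 14 (1R,2S,4aR,8aR)-4a,8-dimethyl-2-(propan-2-yl)-1,2,3,4,4a,5,6,8a-octahydronaphthalen-1-ol (axial 6β-OH)
Conditions: LiAlH4, THF, −78 °C
Reagents that add atoms: none
Why: Hydride reduction under steric approach control: the β (axial) trajectory at C6 is blocked by the syn-axial C10 methyl, so hydride should add from the α face and give the axial 6β-alcohol (any 6α-alcohol is 12 and can be re-oxidised).

Step 8
Reactants: 14 (1R,2S,4aR,8aR)-4a,8-dimethyl-2-(propan-2-yl)-1,2,3,4,4a,5,6,8a-octahydronaphthalen-1-ol; 15 benzoyl chloride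
Product: 16 (1R,2S,4aR,8aR)-4a,8-dimethyl-2-(propan-2-yl)-1,2,3,4,4a,5,6,8a-octahydronaphthalen-1-yl benzoate
Conditions: BzCl, pyridine, DMAP (cat.), CH2Cl2, 0 to 40 °C
Reagents that add atoms: benzoyl chloride 15, O=C(Cl)c1ccccc1
Why: DMAP-catalysed acylation of the only hydroxyl group should install the benzoate and remove the free OH that would otherwise direct the next epoxidation to the β face.

Step 9
Reactants: 16 (1R,2S,4aR,8aR)-4a,8-dimethyl-2-(propan-2-yl)-1,2,3,4,4a,5,6,8a-octahydronaphthalen-1-yl benzoate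
Product: 17 3α,4α-epoxide of 16 (oxirane oxygen on the face opposite to the C10 methyl; C4 methyl β)
Conditions: mCPBA, NaHCO3, CH2Cl2, 0 °C
Reagents that add atoms: mCPBA (3-chloroperoxybenzoic acid), OOC(=O)c1cccc(Cl)c1
Why: Prilezhaev epoxidation of the only alkene should occur from the α face, because the β face of C3=C4 is shielded by the axial C10 methyl and the axial C6 benzoate; this sets C3.

Step 10
Reactants: 17 3α,4α-epoxide of 16
Product: 18 (1R,2S,4aS,7R,8R,8aS)-7,8-dihydroxy-4a,8-dimethyl-2-(propan-2-yl)decahydronaphthalen-1-yl benzoate (CNP0187831.1)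
Conditions: HClO4 (cat.), THF/H2O, 0 °C to rt
Reagents that add atoms: water, O
Why: Acid-catalysed epoxide hydrolysis: water should open the protonated epoxide at the tertiary C4 from the β face with inversion, Markovnikov and trans-diaxial (Fürst–Plattner) preferences coinciding, which gives the 3α,4β-diol with the C4 methyl α; participation of the 6β-benzoate carbonyl at C4 would deliver oxygen to the same face.

**Compound list**

1 | (2E)-3-methylpent-2-en-4-yn-1-ol | OC/C=C(C)/C#C | starting material
2 | (2E)-3-methylpenta-2,4-dien-1-ol | OC/C=C(C)/C=C | intermediate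
3 | (2E)-3-methylpenta-2,4-dienal | O=C/C=C(C)/C=C | intermediate
4 | (Z)-4-methylpent-2-ene | C/C=C\C(C)C | starting material
5 | [(2Z)-4-methylpent-2-en-1-yl]potassium | [K]C/C=C\C(C)C | intermediate
6 | B-[(2Z)-4-methylpent-2-en-1-yl]bis[(1R,2S,3R,5R)-2,6,6-trimethylbicyclo[3.1.1]heptan-3-yl]borane | CC(C)/C=C\CB([C@@H]1C[C@@H]2C[C@H]([C@H]1C)C2(C)C)[C@@H]1C[C@@H]2C[C@H]([C@H]1C)C2(C)C | intermediate
7 | diisopinocampheylborinate ester of 8 | CC(C)[C@H](C=C)[C@H](OB([C@@H]1C[C@@H]2C[C@H]([C@H]1C)C2(C)C)[C@@H]1C[C@@H]2C[C@H]([C@H]1C)C2(C)C)/C=C(C)/C=C | intermediate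
8 | (3R,4S,5E)-6-methyl-3-(propan-2-yl)octa-1,5,7-trien-4-ol | CC(C)[C@H](C=C)[C@H](O)/C=C(C)/C=C | intermediate
9 | 2-bromopropene | CC(Br)=C | starting material
10 | 9-[(3S,4S,5E)-4-hydroxy-6-methyl-3-(propan-2-yl)octa-5,7-dien-1-yl]-9-borabicyclo[3.3.1]nonane | CC(C)[C@H](CCB1C2CCCC1CCC2)[C@H](O)/C=C(C)/C=C | intermediate
11 | (3E,5S,6S)-3,9-dimethyl-6-(propan-2-yl)deca-1,3,9-trien-5-ol | CC(C)[C@H](CCC(C)=C)[C@H](O)/C=C(C)/C=C | intermediate
12 | (1S,2S,4aR,8aR)-4a,8-dimethyl-2-(propan-2-yl)-1,2,3,4,4a,5,6,8a-octahydronaphthalen-1-ol | CC(C)[C@@H]1CC[C@@]2(C)CCC=C(C)[C@@H]2[C@H]1O | intermediate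
13 | (2S,4aR,8aR)-4a,8-dimethyl-2-(propan-2-yl)-3,4,4a,5,6,8a-hexahydronaphthalen-1(2H)-one | CC(C)[C@@H]1CC[C@@]2(C)CCC=C(C)[C@@H]2C1=O | intermediate
14 | (1R,2S,4aR,8aR)-4a,8-dimethyl-2-(propan-2-yl)-1,2,3,4,4a,5,6,8a-octahydronaphthalen-1-ol | CC(C)[C@@H]1CC[C@@]2(C)CCC=C(C)[C@@H]2[C@@H]1O | intermediate
15 | benzoyl chloride | O=C(Cl)c1ccccc1 | starting material
16 | (1R,2S,4aR,8aR)-4a,8-dimethyl-2-(propan-2-yl)-1,2,3,4,4a,5,6,8a-octahydronaphthalen-1-yl benzoate | CC(C)[C@@H]1CC[C@@]2(C)CCC=C(C)[C@@H]2[C@@H]1OC(=O)c1ccccc1 | intermediate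
17 | 3α,4α-epoxide of 16 | CC(C)[C@@H]1CC[C@@]2(C)CC[C@H]3O[C@@]3(C)[C@@H]2[C@@H]1OC(=O)c1ccccc1 | intermediate
18 | (1R,2S,4aS,7R,8R,8aS)-7,8-dihydroxy-4a,8-dimethyl-2-(propan-2-yl)decahydronaphthalen-1-yl benzoate | CC(C)[C@@H]1CC[C@@]2(C)CC[C@@H](O)[C@](C)(O)[C@@H]2[C@@H]1OC(=O)c1ccccc1 | target

**Total step count:** 10. **Longest linear sequence:** 10 steps (1 to 18).

**Steps most likely to fail**

Step 5. The unactivated cycloaddition may be too slow at temperatures the free dienylic alcohol tolerates, so that dehydration or polymerisation of the diene competes, and cis-fused addition may not be fully suppressed. The fallback sets out from 11 and comes back at 13. Oxidation of 11 with MnO2 (CH2Cl2, rt) should give the dienone (3E,6S)-3,9-dimethyl-6-(propan-2-yl)deca-1,3,9-trien-5-one F1. Its acyl-substituted, LUMO-lowered diene should add to the electron-rich 1,1-disubstituted alkene at lower temperature (toluene, BHT, 150–170 °C). The cycloadduct is ketone 13 directly, which makes step 6 unnecessary. The trade-off is that the ring fusion then rests on the anti preference of the tether and the diene face on C7 alone.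

Step 4. Hydroboration may also attack the terminal vinyl group of the conjugated diene, and the palladium catalyst may ionise the dienylic alcohol. The fallback sets out from 8 and comes back at 11. The diene is masked by cheletropic addition of SO2 (liquid SO2, hydroquinone, sealed tube, rt) as the 3-sulfolene 2-[(1S,2R)-1-hydroxy-2-(propan-2-yl)but-3-en-1-yl]-3-methyl-2,5-dihydrothiophene 1,1-dioxide F2, a mixture at the new sulfone-bearing carbon. Hydroboration with 9-BBN (THF, 0 °C to rt) should give the alkylborane 2-[(1S,2S)-4-(9-borabicyclo[3.3.1]nonan-9-yl)-1-hydroxy-2-(propan-2-yl)butyl]-3-methyl-2,5-dihydrothiophene 1,1-dioxide F3, which is not isolated. Coupling with 9 (Pd(dppf)Cl2, K3PO4, THF/H2O, rt to 40 °C) then gives the chain-extended sulfolene 2-[(1S,2S)-1-hydroxy-5-methyl-2-(propan-2-yl)hex-5-en-1-yl]-3-methyl-2,5-dihydrothiophene 1,1-dioxide F4. Thermal extrusion of SO2 (toluene, NaHCO3, 110 °C) should return the (E)-diene 11 stereospecifically.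

Step 10. The tertiary C4 cation may eliminate to allylic alcohols, or the benzoyl group may migrate from O6 to O4 after capture of the cation by the benzoate carbonyl. The fallback sets out from 14 and comes back at 18, and avoids a cation at C4. Hydroxyl-directed epoxidation of 14 (VO(acac)2, t-BuOOH, CH2Cl2) should give the 3β,4β-epoxy-6β-alcohol F5. Trans-diaxial opening at the secondary C3 from the α face with BnONa in BnOH (110 °C) should give the 3α-benzyloxy-4β,6β-diol F6. Benzoylation of its only secondary hydroxyl with 15 (DMAP, pyridine) gives the 3α-benzyloxy-4β-hydroxy-6β-benzoate F7, and hydrogenolysis (H2, Pd/C, EtOAc) gives 18.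

**Further compounds**

F1 | step 5 | (3E,6S)-3,9-dimethyl-6-(propan-2-yl)deca-1,3,9-trien-5-one | CC(C)[C@H](CCC(C)=C)C(=O)/C=C(C)/C=C
F2 | step 4 | 2-[(1S,2R)-1-hydroxy-2-(propan-2-yl)but-3-en-1-yl]-3-methyl-2,5-dihydrothiophene 1,1-dioxide | CC(C)[C@H](C=C)[C@H](O)C1C(C)=CCS1(=O)=O
F3 | step 4 | 2-[(1S,2S)-4-(9-borabicyclo[3.3.1]nonan-9-yl)-1-hydroxy-2-(propan-2-yl)butyl]-3-methyl-2,5-dihydrothiophene 1,1-dioxide | CC(C)[C@H](CCB1C2CCCC1CCC2)[C@H](O)C1C(C)=CCS1(=O)=O
F4 | step 4 | 2-[(1S,2S)-1-hydroxy-5-methyl-2-(propan-2-yl)hex-5-en-1-yl]-3-methyl-2,5-dihydrothiophene 1,1-dioxide | CC(C)[C@H](CCC(C)=C)[C@H](O)C1C(C)=CCS1(=O)=O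
F5 | step 10 | 3β,4β-epoxide of 14 (3β,4β-epoxy-6β-alcohol) | CC(C)[C@@H]1CC[C@@]2(C)CC[C@@H]3O[C@]3(C)[C@@H]2[C@@H]1O
F6 | step 10 | 3α-benzyloxy-4β,6β-diol | CC(C)[C@@H]1CC[C@@]2(C)CC[C@@H](OCc3ccccc3)[C@](C)(O)[C@@H]2[C@@H]1O
F7 | step 10 | 3α-benzyloxy-4β-hydroxy-6β-benzoate | CC(C)[C@@H]1CC[C@@]2(C)CC[C@@H](OCc3ccccc3)[C@](C)(O)[C@@H]2[C@@H]1OC(=O)c1ccccc1
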